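**Strategy.** Numbering: C1 is the ring ketone, C2=C3 the alkene, C4 and C5 the ring carbinols (C5 quaternary) and C6 the acetoxy-bearing side-chain carbon. Everything rests on breaking the C1–C5 acyloin bond of the five-membered ring. Because O4 and C6 are cis on that ring, O4 and O6 can be held in one six-membered di-tert-butylsilylene ring. The precursor is this dioxasilinane with C5 as its ketone and C1 as an aldehyde on a three-carbon arm at C4. A carbene-catalysed crossed benzoin reaction then forms C1–C5, the carbocycle and the C5 stereocentre (hydroxyl trans to O4) in one operation. The acetate is finally placed on O5 and moved to the neighbouring O6.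

Key step: step 9

Remark: the labels C1–C20 follow the ring numbering of the target in all intermediates (C7–C20 is the tetradecyl chain). The CIP label of C5 changes from S to R in step 13 only because acetylation of O6 swaps the ranks of C4 and C6. Both starting materials are taken to be purchasable.

**Route**

Step 1
Reactants: 1 4-(benzyloxy)butanoic acid
Product: 3 4-(benzyloxy)-N-methoxy-N-methylbutanamide, via acyl imidazolide 2 (not isolated)
Conditions: CDI, CH2Cl2, rt; then MeNH(OMe)·HCl, rt
Reagents that add atoms: N,O-dimethylhydroxylamine hydrochloride, CNOC.Cl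
Why: Amide coupling through the acyl imidazolide (CDI activation) is a standard entry to a Weinreb amide and leaves the benzyl ether untouched.

Step 2
Reactants: 3 4-(benzyloxy)-N-methoxy-N-methylbutanamide; 4 1-hexadecyne
Product: 7 1-(benzyloxy)icos-5-yn-4-one, via hexadecynyllithium 5 (not isolated), via lithium hemiaminal adduct 6 (not isolated)
Conditions: 4, nBuLi, THF, −78 °C; then 3, −78 → 0 °C; 1 M HCl, 0 °C
Reagents that add atoms: none
Why: Weinreb ketone synthesis, in which the lithium acetylide adds only once because the N-methoxy chelate holds the tetrahedral adduct until the acidic quench releases the ynone.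

Step 3
Reactants: 7 1-(benzyloxy)icos-5-yn-4-one
Product: 8 (4R)-1-(benzyloxy)icos-5-yn-4-ol
Conditions: Ru[(R,R)-TsDPEN](p-cymene) (1 mol%), iPrOH, rt
Reagents that add atoms: none
Why: Noyori–Ikariya asymmetric transfer hydrogenation of an alkynyl ketone, in which the alkyne plays the role of the aryl group in the usual transition-state model, so the (R,R)-catalyst should deliver hydride to the face that gives the 4R carbinol (C4 is set here) without touching the alkyne or the benzyl ether.

Step 4
Reactants: 8 (4R)-1-(benzyloxy)icos-5-yn-4-ol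
Product: 9 (4R,5Z)-1-(benzyloxy)icos-5-en-4-ol
Conditions: H2 (1 atm), Pd/CaCO3 poisoned with Pb(OAc)2, quinoline, EtOAc, rt
Reagents that add atoms: none
Why: Semi-hydrogenation over the lead-poisoned palladium catalyst (Lindlar reduction) adds hydrogen syn to the alkyne and stops at the Z-alkene, and the benzyl ether is not cleaved over this deactivated catalyst.

Step 5
Reactants: 9 (4R,5Z)-1-(benzyloxy)icos-5-en-4-ol
Product: 10 (4R,5S,6S)-1-(benzyloxy)icosane-4,5,6-triol
Conditions: OsO4 (2 mol%), NMO, acetone/H2O, 0 °C → rt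
Reagents that add atoms: N-methylmorpholine N-oxide, C[N+]1([O-])CCOCC1; water, O
Why: Upjohn dihydroxylation adds both oxygens syn to the Z-alkene on the face anti to the allylic hydroxyl (Kishi's empirical rule, reinforced by 1,3-allylic strain in a Z-alkene), so O5 ends anti to O4 and O6 anti to O5, which places O4 and O6 syn and sets C6 as S (the E-isomer would give the unwanted 4,6-anti triol by the same rule, and C5 is erased later).

Step 6
Reactants: 10 (4R,5S,6S)-1-(benzyloxy)icosane-4,5,6-triol
Product: 11 (4R,5S,6S)-4-[3-(benzyloxy)propyl]-2,2-di-tert-butyl-6-tetradecyl-1,3,2-dioxasilinan-5-ol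
Conditions: tBu2Si(OTf)2, 2,6-lutidine, CH2Cl2, 0 °C
Reagents that add atoms: di-tert-butylsilyl bis(trifluoromethanesulfonate), CC(C)(C)[Si](OS(=O)(=O)C(F)(F)F)(OS(=O)(=O)C(F)(F)F)C(C)(C)C
Why: Silylene protection of a diol, in which the di-tert-butylsilylene unit strongly prefers the six-membered 1,3-dioxasilinane over a strained five-membered ring and the syn-4,6 diol closes to a chair with all three carbon substituents equatorial, leaving the more hindered central O5 free.

Step 7
Reactants: 11 (4R,5S,6S)-4-[3-(benzyloxy)propyl]-2,2-di-tert-butyl-6-tetradecyl-1,3,2-dioxasilinan-5-ol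
Product: 12 3-[(4R,5S,6S)-2,2-di-tert-butyl-5-hydroxy-6-tetradecyl-1,3,2-dioxasilinan-4-yl]propan-1-ol
Conditions: H2 (1 atm), Pd/C, EtOAc, rt
Reagents that add atoms: none
Why: Hydrogenolysis of the benzyl ether over palladium on carbon is neutral and affects neither the silylene nor the free secondary alcohol.

Step 8
Reactants: 12 3-[(4R,5S,6S)-2,2-di-tert-butyl-5-hydroxy-6-tetradecyl-1,3,2-dioxasilinan-4-yl]propan-1-ol
Product: 13 3-[(4R,6S)-2,2-di-tert-butyl-5-oxo-6-tetradecyl-1,3,2-dioxasilinan-4-yl]propanal
Conditions: (COCl)2, DMSO, CH2Cl2, −78 °C; iPr2NEt, −78 → −30 °C; cold pH 7 buffer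
Reagents that add atoms: none
Why: Double Swern oxidation, in which both hydroxyls become alkoxysulfonium ions before any base is added so that no hydroxy aldehyde can close to a lactol and over-oxidise, while the hindered amine at low temperature limits enolisation at C4 and C6.

Step 9
Reactants: 13 3-[(4R,6S)-2,2-di-tert-butyl-5-oxo-6-tetradecyl-1,3,2-dioxasilinan-4-yl]propanal
Product: 14 (4S,4aS,7aR)-2,2-di-tert-butyl-4a-hydroxy-4-tetradecylhexahydrocyclopenta[d][1,3,2]dioxasilin-5-one (cis-fused; chain labels 4R,5S,6S)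
Conditions: 2-(pentafluorophenyl)-6,7-dihydro-5H-pyrrolo[2,1-c][1,2,4]triazol-2-ium tetrafluoroborate (10 mol%), Et3N (10 mol%), toluene (0.02 M), rt
Reagents that add atoms: none
Why: The carbene released from the triazolium salt adds to the C1 aldehyde, proton transfer gives the Breslow enaminol, its C1 attacks the C5 ketone, and collapse of the adduct expels the carbene and leaves the tertiary acyloin; the closest known reaction type is the carbene-catalysed intramolecular crossed aldehyde–ketone benzoin cyclisation of keto-aldehydes to 2-hydroxycycloalkanones. The cyclopentanone closes in a 5-exo-trig mode onto C5, which is a ring atom of the dioxasilinane chair. The one new stereocentre, C5, is controlled by that ring: the three-carbon arm is equatorial on C4 and a five-membered ring annulated through the adjacent carbonyl carbon strongly prefers cis fusion, so C1 enters on the axial face and the new hydroxyl ends equatorial, trans to O4, with C6 cis to O4. The step needs the crossed mode to win over aldehyde self-coupling and aldol chemistry, which high dilution, the 1,5-relationship of the two carbonyls and the two alpha-oxygens that make the C5 ketone an unusually good acceptor should secure. Enolisation towards C4 or C6 would erode not only the cis relationship but, by epimerisation at either centre, the enantiomeric purity, so the base is weak and substoichiometric. Because the benzoin addition is reversible, the more stable cis-fused bicycle should accumulate.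

Step 10
Reactants: 14 (4S,4aS,7aR)-2,2-di-tert-butyl-4a-hydroxy-4-tetradecylhexahydrocyclopenta[d][1,3,2]dioxasilin-5-one
Product: 15 (4S,4aS,7aR)-2,2-di-tert-butyl-5-oxo-4-tetradecylhexahydrocyclopenta[d][1,3,2]dioxasilin-4a-yl acetate
Conditions: Ac2O, DMAP, Et3N, CH2Cl2, rt → 40 °C
Reagents that add atoms: acetic anhydride, CC(=O)OC(C)=O
Why: DMAP-catalysed acyl transfer (Steglich-type acetylation) to the only free hydroxyl, which is tertiary but equatorial on the silylene chair, places the acetyl group unambiguously on O5 while O4 and O6 stay tied in the silylene.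

Step 11
Reactants: 15 (4S,4aS,7aR)-2,2-di-tert-butyl-5-oxo-4-tetradecylhexahydrocyclopenta[d][1,3,2]dioxasilin-4a-yl acetate
Product: 17 (4S,4aS,7aR)-2,2-di-tert-butyl-5-oxo-4-tetradecyl-4,4a,5,7a-tetrahydrocyclopenta[d][1,3,2]dioxasilin-4a-yl acetate (C2=C3 enone in chain labels), via trimethylsilyl enol ether 16 (not isolated)
Conditions: TMSOTf, Et3N, CH2Cl2, 0 °C; then Pd(OAc)2, MeCN, rt
Reagents that add atoms: none
Why: Saegusa–Ito oxidation, in which the ketone can enolise only towards C2 because C5 is quaternary and palladium diacetate converts the silyl enol ether by beta-hydride elimination from C3 into the C2=C3 enone without touching any stereocentre.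

Step 12
Reactants: 17 (4S,4aS,7aR)-2,2-di-tert-butyl-5-oxo-4-tetradecyl-4,4a,5,7a-tetrahydrocyclopenta[d][1,3,2]dioxasilin-4a-yl acetate
Product: 18 (1S,5R)-5-hydroxy-1-[(1S)-1-hydroxypentadecyl]-2-oxocyclopent-3-en-1-yl acetate
Conditions: HF·pyridine, pyridine, THF, 0 °C → rt
Reagents that add atoms: none
Why: Fluoride-driven cleavage of the di-tert-butylsilylene (formation of two strong Si–F bonds) under buffered, non-basic conditions frees O4 and O6 without disturbing the enone or the acetate, and since C5 bears no hydrogen the 4-hydroxy enone cannot eliminate.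

Step 13
Reactants: 18 (1S,5R)-5-hydroxy-1-[(1S)-1-hydroxypentadecyl]-2-oxocyclopent-3-en-1-yl acetate
Product: 19 (1S)-1-[(1R,5R)-1,5-dihydroxy-2-oxocyclopent-3-en-1-yl]pentadecyl acetate (target; 4R,5R,6S in the ring numbering)
Conditions: DBU (0.1 equiv), CH2Cl2, −20 → 0 °C; AcOH quench
Reagents that add atoms: none
Why: Base-catalysed 1,2-acyl migration through a five-membered cyclic orthoacid moves the acetyl group from the crowded tertiary O5 to the adjacent secondary O6, which relieves steric strain, whereas direct transfer to O4 is blocked because O4 and O5 are trans on the five-membered ring.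

**Compound list**

1 | 4-(benzyloxy)butanoic acid | OC(=O)CCCOCc1ccccc1 | starting material
2 | 4-(benzyloxy)-1-(1H-imidazol-1-yl)butan-1-one | O=C(CCCOCc1ccccc1)n1ccnc1 | intermediate
3 | 4-(benzyloxy)-N-methoxy-N-methylbutanamide | CON(C)C(=O)CCCOCc1ccccc1 | intermediate
4 | 1-hexadecyne | CCCCCCCCCCCCCCC#C | starting material
5 | hexadec-1-yn-1-yllithium | [Li]C#CCCCCCCCCCCCCCC | intermediate
6 | lithium hemiaminal adduct of 5 and 3 | CCCCCCCCCCCCCCC#CC(O[Li])(CCCOCc1ccccc1)N(C)OC | intermediate
7 | 1-(benzyloxy)icos-5-yn-4-one | CCCCCCCCCCCCCCC#CC(=O)CCCOCc1ccccc1 | intermediate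
8 | (4R)-1-(benzyloxy)icos-5-yn-4-ol | CCCCCCCCCCCCCCC#C[C@H](O)CCCOCc1ccccc1 | intermediate
9 | (4R,5Z)-1-(benzyloxy)icos-5-en-4-ol | CCCCCCCCCCCCCC/C=C\[C@H](O)CCCOCc1ccccc1 | intermediate
10 | (4R,5S,6S)-1-(benzyloxy)icosane-4,5,6-triol | CCCCCCCCCCCCCC[C@H](O)[C@H](O)[C@H](O)CCCOCc1ccccc1 | intermediate
11 | (4R,5S,6S)-4-[3-(benzyloxy)propyl]-2,2-di-tert-butyl-6-tetradecyl-1,3,2-dioxasilinan-5-ol | CCCCCCCCCCCCCC[C@@H]1O[Si](C(C)(C)C)(C(C)(C)C)O[C@H](CCCOCc2ccccc2)[C@H]1O | intermediate
12 | 3-[(4R,5S,6S)-2,2-di-tert-butyl-5-hydroxy-6-tetradecyl-1,3,2-dioxasilinan-4-yl]propan-1-ol | CCCCCCCCCCCCCC[C@@H]1O[Si](C(C)(C)C)(C(C)(C)C)O[C@H](CCCO)[C@H]1O | intermediate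
13 | 3-[(4R,6S)-2,2-di-tert-butyl-5-oxo-6-tetradecyl-1,3,2-dioxasilinan-4-yl]propanal (cis-4,6) | CCCCCCCCCCCCCC[C@@H]1O[Si](C(C)(C)C)(C(C)(C)C)O[C@H](CCC=O)C1=O | intermediate
14 | (4S,4aS,7aR)-2,2-di-tert-butyl-4a-hydroxy-4-tetradecylhexahydrocyclopenta[d][1,3,2]dioxasilin-5-one (cis-fused) | CCCCCCCCCCCCCC[C@H](O[Si]2(C(C)(C)C)C(C)(C)C)[C@@]1(O)C(=O)CC[C@H]1O2 | intermediate
15 | (4S,4aS,7aR)-2,2-di-tert-butyl-5-oxo-4-tetradecylhexahydrocyclopenta[d][1,3,2]dioxasilin-4a-yl acetate | CCCCCCCCCCCCCC[C@H](O[Si]2(C(C)(C)C)C(C)(C)C)[C@@]1(OC(C)=O)C(=O)CC[C@H]1O2 | intermediate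
16 | trimethylsilyl enol ether of 15 (C1–O–SiMe3, C1=C2) | CCCCCCCCCCCCCC[C@H](O[Si]2(C(C)(C)C)C(C)(C)C)[C@@]1(OC(C)=O)C(O[Si](C)(C)C)=CC[C@H]1O2 | intermediate
17 | (4S,4aS,7aR)-2,2-di-tert-butyl-5-oxo-4-tetradecyl-4,4a,5,7a-tetrahydrocyclopenta[d][1,3,2]dioxasilin-4a-yl acetate | CCCCCCCCCCCCCC[C@H](O[Si]2(C(C)(C)C)C(C)(C)C)[C@@]1(OC(C)=O)C(=O)C=C[C@H]1O2 | intermediate
18 | (1S,5R)-5-hydroxy-1-[(1S)-1-hydroxypentadecyl]-2-oxocyclopent-3-en-1-yl acetate | CCCCCCCCCCCCCC[C@H](O)[C@@]1(OC(C)=O)C(=O)C=C[C@H]1O | intermediate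
19 | (1S)-1-[(1R,5R)-1,5-dihydroxy-2-oxocyclopent-3-en-1-yl]pentadecyl acetate | CCCCCCCCCCCCCC[C@H](OC(C)=O)[C@@]1(O)C(=O)C=C[C@H]1O | target

**Count and risks**

Total step count: 13. Longest linear sequence: 13 steps (1 → 19); 1-hexadecyne 4 enters at step 2.

Step 9 (key ring closure). Intermolecular aldehyde–aldehyde coupling or amine-induced enolisation at C4/C6 may outrun attack on the hindered C5 ketone, or the adduct may revert. The fallback sets out from 13 and forms the same C1–C5 bond reductively. Samarium diiodide (SmI2, THF, tBuOH, −78 °C) reduces the aldehyde first, and its ketyl adds to C5 under the same ring constraint, which should give the silylene-bridged cis-cyclopentane-1,2-diol F1. Oxidation of its secondary C1 hydroxyl (SO3·pyridine, DMSO, iPr2NEt; the tertiary hydroxyl cannot be oxidised) comes back to the route at 14.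

Step 13 (acetyl shift). The acetyl group may travel on from O6 to O4 by a slower 1,3-shift, since O4 and O6 are syn, or the base may open the beta-hydroxy ketone by retro-aldol cleavage. The fallback sets out from 14 and puts the acetate directly on O6. Excess TMSOTf/Et3N gives the bis(trimethylsilyl) derivative F2 (enol ether at C1, silyl ether at O5), and Pd(OAc)2 in MeCN gives the O5-silylated enone F3. HF·pyridine removes both silicon groups to give the enone triol F4. Bu2SnO in MeOH at reflux forms the O5,O6-dibutylstannylene acetal F5 of the vicinal diol, and AcCl (CH2Cl2, 0 °C) acylates its secondary oxygen, O6, coming back to the route at 19.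

Step 5 (osmylation). Facial discrimination with a free allylic hydroxyl may be too weak, so that much 5,6-epimeric triol (which leads to a trans silylene) forms. The fallback sets out from 9. TBSCl/imidazole (DMF) gives the allylic silyl ether F6, whose bulkier allylic substituent should sharpen the anti preference in the OsO4/NMO dihydroxylation to the diol F7. TBAF in THF then comes back to the route at 10.

**Further compounds**

F1 | step 9 | cis-fused silylene-bridged cyclopentane-1,2-diol (C1 carbinol of 14, C1 hydroxyl cis to O5) | CCCCCCCCCCCCCC[C@H](O[Si]2(C(C)(C)C)C(C)(C)C)[C@@]1(O)[C@H](O)CC[C@H]1O2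
F2 | step 13 | bis(trimethylsilyl) derivative of 14 (C1 enol ether and O5 ether) | CCCCCCCCCCCCCC[C@H](O[Si]2(C(C)(C)C)C(C)(C)C)[C@@]1(O[Si](C)(C)C)C(O[Si](C)(C)C)=CC[C@H]1O2
F3 | step 13 | O5-trimethylsilyl silylene-bridged cyclopentenone | CCCCCCCCCCCCCC[C@H](O[Si]2(C(C)(C)C)C(C)(C)C)[C@@]1(O[Si](C)(C)C)C(=O)C=C[C@H]1O2
F4 | step 13 | (4R,5S)-4,5-dihydroxy-5-[(1S)-1-hydroxypentadecyl]cyclopent-2-en-1-one | CCCCCCCCCCCCCC[C@H](O)[C@@]1(O)C(=O)C=C[C@H]1O
F5 | step 13 | O5,O6-dibutylstannylene acetal of F4 | CCCCCCCCCCCCCC[C@@H]1O[Sn](CCCC)(CCCC)O[C@@]12C(=O)C=C[C@H]2O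
F6 | step 5 | (4R,5Z)-1-(benzyloxy)-4-[(tert-butyldimethylsilyl)oxy]icos-5-ene | CCCCCCCCCCCCCC/C=C\[C@H](O[Si](C)(C)C(C)(C)C)CCCOCc1ccccc1
F7 | step 5 | (4R,5S,6S)-1-(benzyloxy)-4-[(tert-butyldimethylsilyl)oxy]icosane-5,6-diol | CCCCCCCCCCCCCC[C@H](O)[C@H](O)[C@H](O[Si](C)(C)C(C)(C)C)CCCOCc1ccccc1
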